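**Remark on labels.** Carbon labels C1–C15 are those of the germacranolide skeleton of the target and are kept for every intermediate (C6 bears the lactone oxygen, C7 bears C11, C12 is the lactone carbonyl, C13 the exocyclic methylene, C14 and C15 the methyls on C10 and C4). The THP acetal carbon in 9–15 and C10 in 11 and 12 are carried as epimer mixtures of no consequence.

## The problem

The target 29 is a ten-membered carbocycle with two trisubstituted Z alkenes (C4=C5 and C9=C10), a cis-fused α-methylene-γ-butyrolactone across C6–C7, a free allylic hydroxyl at C1, an acetate at C3 and an angelate at C8. Direct closure of a ten-membered ring is costly, and neither Z geometry can be entrusted to a macrocyclising olefination or metathesis. Of the five stereocentres (1S, 3S, 6R, 7R, 8R), C6, C7 and C8 are contiguous, so C7 can relay to C6 and C8. C1 and C3 are cut off from that triad by sp2 carbons and need reagent control. The α-methylene lactone is a Michael acceptor that does not tolerate organometallics, amines or strong base, and its allylic C7–H lets base move the alkene into the ring. The angelate isomerises to the tiglate under nucleophilic catalysis, the three allylic C–O bonds ionise under acid, and a free C1 hydroxyl lies cis across C9=C10 to C8, where it would add to a C8 ketone. The enabling feature is that C3 and C8 are both oxygenated, lie 1,6 across the ring, and are each bonded to the alkene of their half. A C3–C8 bond therefore folds the macrocycle into a cis-fused bicycle: ring A (C3–C4–C5–C6–C7–C8) and ring B (C8–C9–C10–C1–C2–C3) are both cyclohexenes whose alkenes are Z by necessity. The two oxygens become a ring-fusion cis-diol, the substrate of a glycol cleavage.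

## Retrosynthesis

**Endgame, 29 back to 23.** The Si–O bond of 28, the angelate C–O bond (26 + 27), the C8–H bond (25), the acetyl C–O bond (24) and the C3–H bond are cut in turn, which leads to the 3,8-diketone 23. Because the two esters differ, the two carbinols must appear one after the other; having both as ketones makes them the direct outcome of one fragmentation. The forward steps must tell the C3 ketone (flanked by a CH2) from the C8 ketone (flanked by the C7 methine) and set 3S and 8R.

**Key cut, 23 back to 21.** In the retro sense a bond is drawn between C3 and C8, turning the diketone into the ditertiary cis-diol 21. The neighbouring cuts are macrocyclic metathesis at C4=C5 or C9=C10, or an intramolecular allylation at C6–C7. All of them close a ten-membered ring and leave the geometry of trisubstituted alkenes to chance. Compound 21 contains only six- and five-membered rings, and both alkenes are already locked Z. The forward step must cleave a hindered glycol under near-neutral conditions without touching the lactone, C7–H or the enones.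

**Lactone, 21 back to 15.** The O6–C12 lactone bond is cut to the 1,4-diol 18 (oxidative lactonisation), the PMB ether 17 is its precursor, the C6–H bond leads to enone 16, and the C6 ketone and C8 hydroxyl are masked in 15 as ketal and THP acetal. Building the α-methylene lactone only after all carbanion chemistry keeps this acceptor away from enolates and hydrides. Carrying C12 as an allylic ether and C6 as a ketal costs three redox or deprotection steps. The hydride must enter C6 anti to the C7 side chain to give the cis relationship.

**Ring B adjustment, 15 back to 12.** The silyl ether, the C1–H bond (14 from enone 13) and the C9=C10 π bond (13 from ketol 12) are removed. A reagent-controlled reduction sets 1S, and the dehydrogenation can only go toward C9 because C3 is quaternary.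

**Annulation, 12 back to 9 and 10.** The C2–C3 and C8–C9 bonds are cut (retro-aldol, retro-Michael), which removes ring B and both tertiary carbinol centres and leaves the monocyclic α-alkoxy enone 9 and 3-methylbut-3-en-2-one 10. The neighbouring plan is to add a vinyl and a four-carbon organometallic to a ring A 1,2-dione and close ring B by metathesis. It is set aside for three reasons:
- such a dione would exist as its enol toward C7, losing that stereocentre and inviting β-elimination of the C6 oxygen;
- two additions that each answer to the C7 substituent and to the other new centre do not reliably give a cis diol;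
- no lactone could be present.

In the annulation the cis diol is a consequence of cis ring fusion. The forward reaction must alkylate a tetrasubstituted enolate anti to the C7 side chain and stop at the ketol.

**C8 oxygen, 9 back to 6.** The acetal and the C8–O bond are cut; the oxygen comes from electrophilic hydroxylation of the only possible enolate of 6. The configuration set here is irrelevant, because C8 is re-enolised in the annulation.

**Ring A and side chain, 6 back to 5 and 3.** The C7–C11 bond is cut as an asymmetric conjugate addition of the alkenylboronate 3 to the quinone monoketal 5. In 5 the dienone carbonyl is C3, the ketal is the latent C6 oxygen and the methyl is already on C4. Compound 5 comes from phenol 4 by oxidative dearomatisation, and 3 from 2,3-dibromopropene 1 via 2. A free C6 ketone could not be used, since the resulting enedione would tautomerise to a hydroquinone. The addition must choose the unsubstituted enone and one enantioface; this is the only absolute stereocontrol needed for C6–C8.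

## Roads not taken

**Alternative 1:** The lactone is cut last, at C7–C11 and C11=C13. In the forward sense the C6 phosphonoacetate A1, a ten-membered (4Z,9Z)-diene with a cis C7–C8 epoxide on the face opposite the C6 oxygen, is deprotonated with NaH. The carbanion opens the epoxide at C7, and the α-phosphono lactone is olefinated with formaldehyde (Horner–Wadsworth–Emmons) to give A2.
- Merits: one flask forms C7–C11, the cis ring fusion (enforced by the tether), the methylene and a free C8 hydroxyl already distinguished from the protected C3 oxygen. No ketone ever flanks C7.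
- Weak points: the route to A1, that is the closure of the ten-membered ring with two Z trisubstituted alkenes, is left open. The epoxide must be placed on one face of a mobile medium ring, and the C8 alkoxide set free may translactonise to the 8,12-lactone.
- Comparison: in the endgame this road is shorter and cleaner than the chosen plan, which has to set two chemoselective ketone reductions against it. The chosen plan is stronger where Alternative 1 is silent: ring formation and alkene geometry come from six-membered-ring chemistry.

**Alternative 2:** The cut is C7–C8. In the forward sense n-BuLi exchanges tin for lithium at C8 of the thirteen-membered stannyl ether A3. The α-alkoxy carbanion attacks C7 in a [2,3]-Wittig shift, O–C13 breaks, C11=C13 appears and the ring contracts to A4.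
- Merits: a thirteen-membered ring is easier to close than a ten-membered one. The key step forms a C–C bond, two stereocentres and the exocyclic methylene at once and frees a differentiated C8 hydroxyl. No ketones at C3 or C8 are needed.
- Weak points: both Z alkenes must be made by separate olefinations. The C7/C8 outcome depends on the folding of a heavily substituted large ring and on the stannane configuration. The C8 carbanion is allylic to C9=C10 and can expel the C1 silyloxy group, and a [1,2]-shift competes. Four different silyl ethers must then be sorted, C12 oxidised and the lactone closed.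
- Comparison: this road is more convergent. The chosen plan has the longer linear sequence but derives ring size and both geometries from two cyclohexenes and applies no strong base to the assembled framework.

**Alternative 3:** The cut is C1–C5. In the forward sense the hydroazulene A5 (C1 tertiary alcohol, C3–C4 epoxide, lactone and angelate in place) is treated with KOtBu or Ti(OiPr)4 (tetravalent titanium). The alkoxide fragments: the C1 ketone forms, C1–C5 breaks, C4=C5 forms and the epoxide opens to the C3 alkoxide, giving A6.
- Merits: the logic is the same as in the chosen plan. The C4=C5 geometry follows stereospecifically from C4/C5, C3 arrives as a stereocentre from the epoxide, and only one ketone (C1) results. Its reduction can be directed by the C3 hydroxyl toward the 1,3-anti diol. In these respects it is at least as good as the chosen plan.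
- Weak points: the fragmentation needs antiperiplanar C1–C5 and C4–O bonds in a hydroazulene with three extra stereocentres (C1, C4, C5). Only one alkene is made by the step. A tertiary alkoxide is generated beside the α-methylene lactone and the angelate (conjugate addition, acyl transfer, tiglate formation), and A6 is a β-hydroxy ketone prone to retro-aldol or dehydration under the same base.
- Comparison: against the single ketone and the pre-set C3 of this road, the chosen plan sets a near-neutral fragmentation, sacrificial stereocentres that are fixed by an annulation, and both alkenes locked before the ring is opened.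

Key step: step 15

## Route

Step 1
Reactants: 1 2,3-dibromoprop-1-ene
Product: 2 1-[(2-bromoprop-2-en-1-yl)oxymethyl]-4-methoxybenzene
Conditions: 4-methoxybenzyl alcohol, NaH, Bu4NI (cat.), THF, 0 → 25 °C
Reagents that add atoms: 4-methoxybenzyl alcohol, COc1ccc(CO)cc1
Why: Williamson ether synthesis; the alkoxide displaces the allylic bromide only, the vinylic bromide being inert to SN2.

Step 2
Reactants: 2 1-[(2-bromoprop-2-en-1-yl)oxymethyl]-4-methoxybenzene
Product: 3 2-{3-[(4-methoxybenzyl)oxy]prop-1-en-2-yl}-4,4,5,5-tetramethyl-1,3,2-dioxaborolane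
Conditions: bis(pinacolato)diboron, PdCl2(PPh3)2 (divalent palladium precatalyst), PPh3, KOPh, toluene, 50 °C
Reagents that add atoms: bis(pinacolato)diboron, CC1(C)OB(OC1(C)C)B1OC(C)(C)C(C)(C)O1
Why: Miyaura borylation of a 1-alkenyl bromide; the weak base KOPh suppresses Suzuki homocoupling and the ether is not an allylic leaving group for zerovalent palladium.

Step 3
Reactants: 4 4-methoxy-2-methylphenol
Product: 5 4,4-dimethoxy-2-methylcyclohexa-2,5-dien-1-one
Conditions: PhI(OAc)2, MeOH, 0 °C
Reagents that add atoms: methanol, CO
Why: Oxidative dearomatisation of a p-methoxyphenol; methanol traps the phenoxenium ion para to oxygen to give the quinone monoketal.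

Step 4
Reactants: 5 4,4-dimethoxy-2-methylcyclohexa-2,5-dien-1-one; 3 2-{3-[(4-methoxybenzyl)oxy]prop-1-en-2-yl}-4,4,5,5-tetramethyl-1,3,2-dioxaborolane
Product: 6 (5R)-4,4-dimethoxy-5-{3-[(4-methoxybenzyl)oxy]prop-1-en-2-yl}-2-methylcyclohex-2-en-1-one
Conditions: [Rh(OH)(C8H12)]2 (monovalent rhodium), (R)-BINAP, KOH (cat.), 1,4-dioxane–H2O, 50 °C
Reagents that add atoms: none
Why: Hayashi–Miyaura asymmetric 1,4-addition; the alkenylrhodium inserts the α-unsubstituted enone of the dienone rather than the α-methyl one and forms C7–C11. (R)-BINAP is chosen by analogy with the sense known for cyclohex-2-enone to give the 7R configuration (5R in the ring numbering of 6).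

Step 5
Reactants: 6 (5R)-4,4-dimethoxy-5-{3-[(4-methoxybenzyl)oxy]prop-1-en-2-yl}-2-methylcyclohex-2-en-1-one
Product: 8 (5S,6S)-6-hydroxy-4,4-dimethoxy-5-{3-[(4-methoxybenzyl)oxy]prop-1-en-2-yl}-2-methylcyclohex-2-en-1-one, via lithium enolate 7 (not isolated)
Conditions: LiN(SiMe3)2, THF, −78 °C; then 3-phenyl-2-(phenylsulfonyl)oxaziridine, −78 °C; aq. NH4Cl
Reagents that add atoms: 3-phenyl-2-(phenylsulfonyl)oxaziridine, O=S(=O)(c1ccccc1)N1OC1c1ccccc1
Why: Davis α'-hydroxylation; C8 is the only enolisable position (C6 is a ketal, C4 is sp2) and oxygen is expected to enter anti to the C7 side chain. This configuration is of no consequence because C8 is re-enolised in step 7.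

Step 6
Reactants: 8 (5S,6S)-6-hydroxy-4,4-dimethoxy-5-{3-[(4-methoxybenzyl)oxy]prop-1-en-2-yl}-2-methylcyclohex-2-en-1-one
Product: 9 (5S,6S)-4,4-dimethoxy-5-{3-[(4-methoxybenzyl)oxy]prop-1-en-2-yl}-2-methyl-6-(tetrahydro-2H-pyran-2-yloxy)cyclohex-2-en-1-one
Conditions: 3,4-dihydro-2H-pyran, PPTS (cat.), CH2Cl2, 25 °C
Reagents that add atoms: 3,4-dihydro-2H-pyran, C1=COCCC1
Why: Acid-catalysed acetalisation under anhydrous conditions that leave the dimethyl ketal intact; unlike a silyl or acyl group, an acetal cannot migrate between the oxygens of the enediolate formed in step 7, and it is removed together with the ketal in step 11.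

Step 7
Reactants: 9 (5S,6S)-4,4-dimethoxy-5-{3-[(4-methoxybenzyl)oxy]prop-1-en-2-yl}-2-methyl-6-(tetrahydro-2H-pyran-2-yloxy)cyclohex-2-en-1-one; 10 3-methylbut-3-en-2-one
Product: 12 cis-fused ketol (C1 ketone; C3–OH; C8–OTHP; C6 dimethyl ketal), via Michael adduct 11 (not isolated)
Conditions: KOtBu (0.2 equiv), t-BuOH–THF, −10 → 0 °C
Reagents that add atoms: none
Why: Robinson-type Michael–aldol sequence stopped at the ketol; the tetrasubstituted C8 enolate should attack the CH2 terminus of 10 anti to the pseudoaxial C7 side chain (C8–O ends on the side-chain face), forming C8–C9. The methyl ketone enolate then closes ring B on the C3 carbonyl (C2–C3) with the cis fusion usual for Robinson ketols, which places C3–OH cis to C8–O. C10 forms as an inconsequential epimer mixture.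

Step 8
Reactants: 12 cis-fused ketol
Product: 13 ring B enone (C1 ketone conjugated with C9=C10)
Conditions: IBX, 4-methoxypyridine N-oxide, DMSO, 25 °C
Reagents that add atoms: none
Why: IBX dehydrogenation of a ketone; desaturation is possible only on the C10 side because C3 is quaternary, and the endocyclic trisubstituted enone is the preferred product over the exocyclic methylene isomer.

Step 9
Reactants: 13 ring B enone
Product: 14 (1S)-allylic alcohol
Conditions: (R)-2-methyl-CBS-oxazaborolidine (0.2 equiv), BH3·SMe2, THF, −30 °C
Reagents that add atoms: none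
Why: Corey–Bakshi–Shibata reduction of an α-methyl enone; with the α-branched alkenyl group as the large substituent and C2H2 as the small one, the (R)-catalyst should deliver hydride to give 1S, the hydroxyl cis to C3–OH on ring B.

Step 10
Reactants: 14 (1S)-allylic alcohol
Product: 15 C1 tert-butyldimethylsilyl ether
Conditions: TBSCl, imidazole, DMF, 25 °C
Reagents that add atoms: tert-butyldimethylsilyl chloride, CC(C)(C)[Si](C)(C)Cl
Why: Selective silylation of the only secondary hydroxyl; the tertiary C3–OH does not react under these conditions.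

Step 11
Reactants: 15 C1 tert-butyldimethylsilyl ether
Product: 16 C6 enone 3,8-diol
Conditions: PPTS, acetone–H2O (9:1), 40 °C
Reagents that add atoms: water, O
Why: Mild acid hydrolysis of the allylic dimethyl ketal and of the tertiary THP acetal in one operation; C3 is now sp3, so the enedione-to-hydroquinone tautomerisation that forbade earlier unmasking of C6 cannot occur, and the secondary silyl ether survives.

Step 12
Reactants: 16 C6 enone 3,8-diol
Product: 17 (6R)-alcohol (3,6,8-triol PMB ether)
Conditions: LiBH(s-Bu)3, THF, −78 °C; aq. NH4Cl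
Reagents that add atoms: none
Why: 1,2-Reduction with a bulky hydride (L-selectride); the β,β-disubstituted enone cannot undergo conjugate reduction, and attack anti to the adjacent C7 side chain should give the C6 hydroxyl cis to it, as needed for the cis lactone.

Step 13
Reactants: 17 (6R)-alcohol
Product: 18 3,6,8,12-tetraol
Conditions: DDQ, CH2Cl2–pH 7 buffer, 0 °C
Reagents that add atoms: none
Why: Oxidative cleavage of the p-methoxybenzyl ether; the silyl ether and the tertiary allylic alcohols are unaffected.

Step 14
Reactants: 18 3,6,8,12-tetraol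
Product: 21 lactone diol (cis-fused 3,8-diol with α-methylene-γ-butyrolactone), via hydroxy enal 19 (not isolated), via lactol 20 (not isolated)
Conditions: Cu(MeCN)4OTf (monovalent copper), 2,2'-bipyridine, TEMPO, N-methylimidazole, air, MeCN, 25 °C
Reagents that add atoms: none
Why: Copper/nitroxyl aerobic oxidative lactonisation of a 1,4-diol; the primary allylic alcohol is oxidised first, the enal is trapped by the cis C6 hydroxyl as the lactol, and a second oxidation gives the lactone. The tertiary glycol is inert here, whereas a hypervalent iodine co-oxidant could cleave it prematurely.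

Step 15
Reactants: 21 lactone diol
Product: 23 (1S,4Z,6R,7R,9Z)-1-(tert-butyldimethylsilyloxy)-3,8-dioxogermacra-4,9,11(13)-trien-12,6-olide, via cyclic lead diester 22 (not isolated)
Conditions: Pb(OAc)4 (tetravalent lead), benzene, 10 °C; filtration through Florisil, used at once
Reagents that add atoms: none
Why: Criegee glycol cleavage: the cis ditertiary diol exchanges two acetates on Pb(OAc)4 to give the five-membered cyclic diester 22, whose two-electron fragmentation breaks C3–C8, forms both C=O bonds and releases Pb(OAc)2 (divalent lead). The closest known reaction type is the lead tetraacetate cleavage of cis-decalin-4a,8a-diols and their unsaturated analogues to cyclodecane-1,6-diones. No ring is closed: the bond shared by ring A and ring B is cut, so the two six-membered rings merge into the ten-membered ring. No stereocentre is created; C3 and C8 become trigonal, C1, C6 and C7 are untouched, and both alkenes keep the Z geometry they had as cyclohexenes. The step needs chemoselectivity for the glycol over four alkenes and their allylic positions, which the cis geometry (O–C–C–O dihedral near 60°) secures by making cyclic ester formation fast. The product has an acidic C7–H between the C8 ketone and C11=C13 and two Z enones, so the medium is aprotic, cold and free of base, and 23 is reduced immediately. The C1 oxygen stays silylated because a free hydroxyl cis across C9=C10 would add to the C8 ketone.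

Step 16
Reactants: 23 ten-membered 3,8-diketone
Product: 24 (1S,3S,4Z,6R,7R,9Z)-1-(tert-butyldimethylsilyloxy)-3-hydroxy-8-oxogermacra-4,9,11(13)-trien-12,6-olide
Conditions: (R)-2-methyl-CBS-oxazaborolidine (0.3 equiv), catecholborane (1.2 equiv), toluene, −78 °C
Reagents that add atoms: none
Why: Corey–Bakshi–Shibata reduction; the C3 carbonyl, flanked by an unhindered CH2 and an α-methyl alkenyl group, is both the more accessible and the better-discriminated ketone, and the (R)-catalyst should give 3S. The C8 carbonyl next to the C7 methine is expected to react more slowly, and the α-methylene lactone is not reduced by catecholborane at this temperature.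

Step 17
Reactants: 24 3-hydroxy-8-ketone
Product: 25 (1S,3S,4Z,6R,7R,9Z)-3-acetoxy-1-(tert-butyldimethylsilyloxy)-8-oxogermacra-4,9,11(13)-trien-12,6-olide
Conditions: Ac2O, pyridine, DMAP (cat.), CH2Cl2, 0 °C
Reagents that add atoms: acetic anhydride, CC(=O)OC(C)=O
Why: Standard acylation of the only free hydroxyl.

Step 18
Reactants: 25 3-acetate 8-ketone
Product: 26 (1S,3S,4Z,6R,7S,8R,9Z)-3-acetoxy-1-(tert-butyldimethylsilyloxy)-8-hydroxygermacra-4,9,11(13)-trien-12,6-olide
Conditions: NaBH4, CeCl3·7H2O, MeOH, −78 °C
Reagents that add atoms: none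
Why: Luche 1,2-reduction of the enone; peripheral hydride attack on the conformer in which C8=O eclipses C7–H should place the new hydroxyl trans to the C7–C11 bond (8R). The acetate and the α-methylene lactone are spared at low temperature. (The C7 descriptor changes to S only because the CIP priority of C8 changes.)

Step 19
Reactants: 26 3-acetate 8-alcohol; 27 (Z)-2-methylbut-2-enoic acid (angelic acid)
Product: 28 (1S,3S,4Z,6R,7R,8R,9Z)-3-acetoxy-8-angeloyloxy-1-(tert-butyldimethylsilyloxy)germacra-4,9,11(13)-trien-12,6-olide
Conditions: 27, 2,4,6-trichlorobenzoyl chloride, Et3N, toluene, 25 °C; then 26, 75 °C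
Reagents that add atoms: none
Why: Yamaguchi-type mixed anhydride esterification without a nucleophilic catalyst, the conditions known to transfer the angeloyl group to hindered secondary alcohols with little isomerisation to the tiglate; the hindered trichlorobenzoyl carbonyl is not attacked.

Step 20
Reactants: 28 8-angelate 1-silyl ether
Product: 29 (1S,3S,4Z,6R,7R,8R,9Z)-3-acetoxy-8-angeloyloxy-1-hydroxygermacra-4,9,11(13)-trien-12,6-olide (target)
Conditions: HF·pyridine, THF–pyridine, 0 → 25 °C
Reagents that add atoms: none
Why: Buffered fluoride desilylation; the mildly acidic medium avoids acyl migration, conjugate addition to the lactone and angelate isomerisation.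

## Compound list

1 | 2,3-dibromoprop-1-ene | C=C(Br)CBr | starting material
2 | 1-[(2-bromoprop-2-en-1-yl)oxymethyl]-4-methoxybenzene | C=C(Br)COCc1ccc(OC)cc1 | intermediate
3 | 2-{3-[(4-methoxybenzyl)oxy]prop-1-en-2-yl}-4,4,5,5-tetramethyl-1,3,2-dioxaborolane | C=C(COCc1ccc(OC)cc1)B1OC(C)(C)C(C)(C)O1 | intermediate
4 | 4-methoxy-2-methylphenol | COc1ccc(O)c(C)c1 | starting material
5 | 4,4-dimethoxy-2-methylcyclohexa-2,5-dien-1-one | COC1(OC)C=CC(=O)C(C)=C1 | intermediate
6 | (5R)-4,4-dimethoxy-5-{3-[(4-methoxybenzyl)oxy]prop-1-en-2-yl}-2-methylcyclohex-2-en-1-one | C=C(COCc1ccc(OC)cc1)[C@H]1CC(=O)C(C)=CC1(OC)OC | intermediate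
7 | lithium enolate of 6 (C3–OLi, C3=C8) | C=C(COCc1ccc(OC)cc1)[C@H]1C=C(O[Li])C(C)=CC1(OC)OC | intermediate (not isolated)
8 | (5S,6S)-6-hydroxy-4,4-dimethoxy-5-{3-[(4-methoxybenzyl)oxy]prop-1-en-2-yl}-2-methylcyclohex-2-en-1-one (hydroxyl trans to the side chain) | C=C(COCc1ccc(OC)cc1)[C@H]1[C@H](O)C(=O)C(C)=CC1(OC)OC | intermediate
9 | (5S,6S)-4,4-dimethoxy-5-{3-[(4-methoxybenzyl)oxy]prop-1-en-2-yl}-2-methyl-6-(tetrahydro-2H-pyran-2-yloxy)cyclohex-2-en-1-one (acetal epimers) | C=C(COCc1ccc(OC)cc1)[C@H]1[C@H](OC2CCCCO2)C(=O)C(C)=CC1(OC)OC | intermediate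
10 | 3-methylbut-3-en-2-one | CC(=O)C(C)=C | starting material
11 | Michael adduct: C8-quaternary 1,5-diketone, C8–OTHP cis to the C7 side chain, C8–CH2CH(CH3)C(O)CH3 on the opposite face | C=C(COCc1ccc(OC)cc1)[C@H]1[C@](OC2CCCCO2)(CC(C)C(C)=O)C(=O)C(C)=CC1(OC)OC | intermediate (not isolated)
12 | cis-fused ketol: ring B C1 ketone with C10 methyl (epimers), C3–OH and C8–OTHP at the ring fusion, C4(CH3)=C5, C6 dimethyl ketal, C7 side chain; C3–O, C8–O and the C7 side chain on one face | C=C(COCc1ccc(OC)cc1)[C@H]1[C@]2(OC3CCCCO3)CC(C)C(=O)C[C@]2(O)C(C)=CC1(OC)OC | intermediate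
13 | ring B enone: as 12 with C9=C10 conjugated to the C1 ketone | C=C(COCc1ccc(OC)cc1)[C@H]1[C@]2(OC3CCCCO3)C=C(C)C(=O)C[C@]2(O)C(C)=CC1(OC)OC | intermediate
14 | (1S)-allylic alcohol: as 13 with C1–OH cis to C3–OH | C=C(COCc1ccc(OC)cc1)[C@H]1[C@]2(OC3CCCCO3)C=C(C)[C@@H](O)C[C@]2(O)C(C)=CC1(OC)OC | intermediate
15 | C1 tert-butyldimethylsilyl ether of 14 | C=C(COCc1ccc(OC)cc1)[C@H]1[C@]2(OC3CCCCO3)C=C(C)[C@@H](O[Si](C)(C)C(C)(C)C)C[C@]2(O)C(C)=CC1(OC)OC | intermediate
16 | C6 enone 3,8-diol: C6 ketone conjugated to C4=C5, free cis C3/C8 diol, C1–OTBS, C12–OPMB | C=C(COCc1ccc(OC)cc1)[C@H]1[C@]2(O)C=C(C)[C@@H](O[Si](C)(C)C(C)(C)C)C[C@]2(O)C(C)=CC1=O | intermediate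
17 | (6R)-alcohol: 3,6,8-triol with C6–OH cis to the C7 side chain, C1–OTBS, C12–OPMB | C=C(COCc1ccc(OC)cc1)[C@H]1[C@]2(O)C=C(C)[C@@H](O[Si](C)(C)C(C)(C)C)C[C@]2(O)C(C)=C[C@H]1O | intermediate
18 | 3,6,8,12-tetraol, C1–OTBS | C=C(CO)[C@H]1[C@]2(O)C=C(C)[C@@H](O[Si](C)(C)C(C)(C)C)C[C@]2(O)C(C)=C[C@H]1O | intermediate
19 | hydroxy enal (C12 aldehyde of 18) | C=C(C=O)[C@H]1[C@]2(O)C=C(C)[C@@H](O[Si](C)(C)C(C)(C)C)C[C@]2(O)C(C)=C[C@H]1O | intermediate (not isolated)
20 | lactol (C12 hemiacetal with O6, anomers) | C=C1C(O)O[C@@H]2C=C(C)[C@@]3(O)C[C@H](O[Si](C)(C)C(C)(C)C)C(C)=C[C@@]3(O)[C@H]12 | intermediate (not isolated)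
21 | (1S,3S,6R,7R,8R)-1-(tert-butyldimethylsilyloxy)-3,8-dihydroxy-3,8-cyclogermacra-4,9,11(13)-trien-12,6-olide (cis-fused diol; C3–OH, C8–OH, O6, C11 and C1–OTBS on one face) | C=C1C(=O)O[C@@H]2C=C(C)[C@@]3(O)C[C@H](O[Si](C)(C)C(C)(C)C)C(C)=C[C@@]3(O)[C@H]12 | intermediate
22 | cyclic lead diester of 21 (O3 and O8 bridged by a diacetoxy lead centre, tetravalent lead) | C=C1C(=O)O[C@@H]2C=C(C)[C@@]3(O[Pb]4(OC(C)=O)OC(C)=O)C[C@H](O[Si](C)(C)C(C)(C)C)C(C)=C[C@@]3(O4)[C@H]12 | intermediate (not isolated)
23 | (1S,4Z,6R,7R,9Z)-1-(tert-butyldimethylsilyloxy)-3,8-dioxogermacra-4,9,11(13)-trien-12,6-olide | C=C1C(=O)O[C@@H]2/C=C(/C)C(=O)C[C@H](O[Si](C)(C)C(C)(C)C)/C(C)=C\C(=O)[C@H]12 | intermediate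
24 | (1S,3S,4Z,6R,7R,9Z)-1-(tert-butyldimethylsilyloxy)-3-hydroxy-8-oxogermacra-4,9,11(13)-trien-12,6-olide | C=C1C(=O)O[C@@H]2/C=C(/C)[C@@H](O)C[C@H](O[Si](C)(C)C(C)(C)C)/C(C)=C\C(=O)[C@H]12 | intermediate
25 | (1S,3S,4Z,6R,7R,9Z)-3-acetoxy-1-(tert-butyldimethylsilyloxy)-8-oxogermacra-4,9,11(13)-trien-12,6-olide | C=C1C(=O)O[C@@H]2/C=C(/C)[C@@H](OC(C)=O)C[C@H](O[Si](C)(C)C(C)(C)C)/C(C)=C\C(=O)[C@H]12 | intermediate
26 | (1S,3S,4Z,6R,7S,8R,9Z)-3-acetoxy-1-(tert-butyldimethylsilyloxy)-8-hydroxygermacra-4,9,11(13)-trien-12,6-olide | C=C1C(=O)O[C@@H]2/C=C(/C)[C@@H](OC(C)=O)C[C@H](O[Si](C)(C)C(C)(C)C)/C(C)=C\[C@@H](O)[C@H]12 | intermediate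
27 | (Z)-2-methylbut-2-enoic acid (angelic acid) | C/C=C(/C)C(=O)O | starting material
28 | (1S,3S,4Z,6R,7R,8R,9Z)-3-acetoxy-8-[(Z)-2-methylbut-2-enoyloxy]-1-(tert-butyldimethylsilyloxy)germacra-4,9,11(13)-trien-12,6-olide | C=C1C(=O)O[C@@H]2/C=C(/C)[C@@H](OC(C)=O)C[C@H](O[Si](C)(C)C(C)(C)C)/C(C)=C\[C@@H](OC(=O)/C(C)=C\C)[C@H]12 | intermediate
29 | (1S,3S,4Z,6R,7R,8R,9Z)-3-acetoxy-8-[(Z)-2-methylbut-2-enoyloxy]-1-hydroxygermacra-4,9,11(13)-trien-12,6-olide | C=C1C(=O)O[C@@H]2/C=C(/C)[C@@H](OC(C)=O)C[C@H](O)/C(C)=C\[C@@H](OC(=O)/C(C)=C\C)[C@H]12 | target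

## Step count and least certain steps

Total: 20 steps. Longest linear sequence: 19 steps (steps 1, 2 and 4–20). Step 3 is a one-step branch.

**Step 15 (key step).** The cleavage itself has close precedent. The likely failure is loss of 23 after it forms: enolisation at C7 with migration of the C11=C13 alkene into conjugation, Z-to-E isomerisation of an enone, or a transannular aldol while the diketone is handled. Fallback, from 21 back to 26: the filtered benzene solution of the cleavage is not concentrated but run directly into excess catecholborane and (R)-2-methyl-CBS-oxazaborolidine at −78 °C. Both carbonyls are reduced and the sensitive diketone is never isolated. The resulting 3,8-diol F1 is then differentiated by acetylation of the less hindered C3 hydroxyl (Ac2O, 2,4,6-collidine, −20 °C), which gives 26.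

**Step 7.** The Michael addition creates a congested quaternary centre from a tetrasubstituted α-alkoxy enolate. It may stall through retro-Michael reversal or polymerisation of 10, and the aldol equilibrium onto a conjugated carbonyl may not favour the ketol. Fallback, from 9 back to 15, building ring B by two additions and a metathesis (this also removes the reliance on steps 8 and 9):
- the lithium enolate of 9 (LiN(SiMe3)2, −78 °C) is added to acetaldehyde to give the aldol adduct F2;
- dehydration with the Burgess reagent can only go toward the methyl group and gives the C8-vinyl ketone F3;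
- LiCH2C(O)N(OMe)Me with CeCl3 adds to the C3 carbonyl to give the β-hydroxy Weinreb amide F4; the cis relationship of the two tertiary oxygens would have to be confirmed here;
- isopropenylmagnesium bromide gives the isopropenyl ketone F5;
- (R)-CBS reduction gives the (1S)-allylic alcohol F6, and TBSCl/imidazole gives the silyl ether F7;
- ring-closing metathesis of F7 with the second-generation Grubbs catalyst RuCl2(H2IMes)(PCy3)(=CHPh) joins the vinyl and isopropenyl groups and returns to 15.

**Step 4.** The 1,1-disubstituted alkenylrhodium must insert next to a quaternary ketal carbon. Slow transmetalation, β-alkoxide elimination from the alkenylrhodium to an allene, or poor facial selectivity may follow. Fallback, from 5 back to 6: the smaller potassium isopropenyltrifluoroborate is added under the same rhodium/(R)-BINAP catalysis to give the isopropenyl adduct F8. Ene-type allylic chlorination (N-chlorosuccinimide, PhSeCl cat.) gives the allylic chloride F9, and displacement with sodium 4-methoxybenzyl oxide gives 6.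

**Step 16.** Catalyst control may be eroded by the conformation of the ten-membered ring (poor facial selectivity), and some C8 reduction may compete. Fallback, from 23 back to 25: C3 is reduced with whichever reagent gives one epimer cleanly (the antipodal catalyst or a substrate-controlled Luche reduction). If this is the (3R)-alcohol F10, Mitsunobu reaction with acetic acid (PPh3, diisopropyl azodicarboxylate) inverts C3 and installs the acetate in one operation, giving 25.

**Step 18.** Facial selectivity at C8 rests on a conformational argument; attack from the other face would give the 8-epimer. Fallback, from 25 back to 28: the (8S)-alcohol F11 is esterified with 27 under Mitsunobu conditions. Inversion gives the 8R angelate 28 directly, with no acyl-transfer catalyst that could isomerise the angelate, so step 19 is bypassed. Competing SN2' substitution at this allylic centre would have to be watched.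

## Further compounds

F1 | step 15 | (1S,3S,4Z,6R,7S,8R,9Z)-1-(tert-butyldimethylsilyloxy)-3,8-dihydroxygermacra-4,9,11(13)-trien-12,6-olide | C=C1C(=O)O[C@@H]2/C=C(/C)[C@@H](O)C[C@H](O[Si](C)(C)C(C)(C)C)/C(C)=C\[C@@H](O)[C@H]12
F2 | step 7 | aldol adduct of 9 with acetaldehyde (C8 quaternary: OTHP cis to the C7 side chain, 1-hydroxyethyl trans; carbinol epimers) | C=C(COCc1ccc(OC)cc1)[C@H]1[C@](OC2CCCCO2)(C(C)O)C(=O)C(C)=CC1(OC)OC
F3 | step 7 | C8-vinyl ketone | C=C(COCc1ccc(OC)cc1)[C@H]1[C@](OC2CCCCO2)(C=C)C(=O)C(C)=CC1(OC)OC
F4 | step 7 | C3 β-hydroxy Weinreb amide (C3–OH cis to C8–OTHP) | C=C(COCc1ccc(OC)cc1)[C@H]1[C@](OC2CCCCO2)(C=C)[C@](O)(CC(=O)N(C)OC)C(C)=CC1(OC)OC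
F5 | step 7 | C1 isopropenyl ketone | C=C(COCc1ccc(OC)cc1)[C@H]1[C@](OC2CCCCO2)(C=C)[C@](O)(CC(=O)C(C)=C)C(C)=CC1(OC)OC
F6 | step 7 | (1S)-allylic alcohol | C=C(COCc1ccc(OC)cc1)[C@H]1[C@](OC2CCCCO2)(C=C)[C@](O)(C[C@H](O)C(C)=C)C(C)=CC1(OC)OC
F7 | step 7 | C1 tert-butyldimethylsilyl ether (metathesis precursor) | C=C(COCc1ccc(OC)cc1)[C@H]1[C@](OC2CCCCO2)(C=C)[C@](O)(C[C@H](O[Si](C)(C)C(C)(C)C)C(C)=C)C(C)=CC1(OC)OC
F8 | step 4 | (5R)-4,4-dimethoxy-2-methyl-5-(prop-1-en-2-yl)cyclohex-2-en-1-one | C=C(C)[C@H]1CC(=O)C(C)=CC1(OC)OC
F9 | step 4 | (5R)-5-(3-chloroprop-1-en-2-yl)-4,4-dimethoxy-2-methylcyclohex-2-en-1-one | C=C(CCl)[C@H]1CC(=O)C(C)=CC1(OC)OC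
F10 | step 16 | (1S,3R,4Z,6R,7R,9Z)-1-(tert-butyldimethylsilyloxy)-3-hydroxy-8-oxogermacra-4,9,11(13)-trien-12,6-olide | C=C1C(=O)O[C@@H]2/C=C(/C)[C@H](O)C[C@H](O[Si](C)(C)C(C)(C)C)/C(C)=C\C(=O)[C@H]12
F11 | step 18 | (1S,3S,4Z,6R,7S,8S,9Z)-3-acetoxy-1-(tert-butyldimethylsilyloxy)-8-hydroxygermacra-4,9,11(13)-trien-12,6-olide | C=C1C(=O)O[C@@H]2/C=C(/C)[C@@H](OC(C)=O)C[C@H](O[Si](C)(C)C(C)(C)C)/C(C)=C\[C@H](O)[C@H]12
A1 | alternative 1 | C6 diethylphosphonoacetate of the ten-membered (4Z,9Z)-diene with a cis C7–C8 epoxide anti to the C6 oxygen, C3–OPMB, C1–OTBS | CCOP(=O)(OCC)CC(=O)O[C@@H]1/C=C(/C)[C@@H](OCc2ccc(OC)cc2)C[C@H](O[Si](C)(C)C(C)(C)C)/C(C)=C\[C@H]2O[C@@H]12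
A2 | alternative 1 | α-methylene cis-lactone with free C8 hydroxyl | C=C1C(=O)O[C@@H]2/C=C(/C)[C@@H](OCc3ccc(OC)cc3)C[C@H](O[Si](C)(C)C(C)(C)C)/C(C)=C\[C@@H](O)[C@H]12
A3 | alternative 2 | thirteen-membered C8-tributylstannyl allylic ether (C8–O–C13; configuration at C8 and geometry of C7=C11 left open) | CCCC[Sn](CCCC)(CCCC)C1OCC(CO[Si](CC)(CC)CC)=C[C@H](O[Si](CC)(CC)CC)/C=C(/C)[C@@H](O[Si](C)(C)C(C)(C)C)C[C@H](O[Si](c2ccccc2)(c2ccccc2)C(C)(C)C)/C(C)=C\1
A4 | alternative 2 | ten-membered C8 alcohol with C11 exocyclic methylene | C=C(CO[Si](CC)(CC)CC)[C@@H]1[C@H](O[Si](CC)(CC)CC)/C=C(/C)[C@@H](O[Si](C)(C)C(C)(C)C)C[C@H](O[Si](c2ccccc2)(c2ccccc2)C(C)(C)C)/C(C)=C\[C@H]1O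
A5 | alternative 3 | hydroazulene C1 tertiary alcohol with C3–C4 epoxide, lactone and C8 angelate (configuration at C1, C4 and C5 left open) | C=C1C(=O)O[C@@H]2C3C4(C)O[C@H]4CC3(O)/C(C)=C\[C@@H](OC(=O)/C(C)=C\C)[C@H]12
A6 | alternative 3 | C1-keto C3-hydroxy germacranolide | C=C1C(=O)O[C@@H]2/C=C(/C)[C@@H](O)CC(=O)/C(C)=C\[C@@H](OC(=O)/C(C)=C\C)[C@H]12
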